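Each initiator is spent once, so its charge is a fixed sum of what impurity destroys and what begins chains, and transfer agent never enters that sum.

    initiator + impurity → spent initiator A (k1 = 1.73 M⁻¹ s⁻¹)
    initiator → spent initiator B (k2 = 6.20 × 10⁻⁸ s⁻¹)
    free monomer + initiator → living end + monomer in chains (k3 = 0.0239 M⁻¹ s⁻¹)
    living end + transfer agent → dead chain (k4 = 0.0196 M⁻¹ s⁻¹)
    free monomer + living end → monomer in chains + living end, rate k5*[living end]*[free monomer] (k5 = 0.128 M⁻¹ s⁻¹)
    free monomer → uncatalysed product (k6 = 7.04 × 10⁻⁶ s⁻¹)

- alder: free monomer 0.050 M; transfer agent 1.50 mM; initiator 5.1 mol%; impurity 2.6 mM; time 20 h
- ash: free monomer 0.050 M; transfer agent 5.00 mM; initiator 5.1 mol%; impurity 2.6 mM; time 20 h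

- which of the two ends with the longer chains by the average number of monomer units in a chain (chains begun, living or dead) ("neither" if they lie within 10%) (alder / ash / neither)
- average number of monomer units in a chain (chains begun, living or dead) at the end, alder
- average number of monomer units in a chain (chains begun, living or dead) at the end, ash

We follow one initiator. Step 2 can be dropped, because its half-life of 130 d far exceeds the 2.6 min of step 1. At the remaining fork the odds are set by the impurity concentration Y against the even level, 0.691 mM, the impurity concentration at which both routes run equally fast, with free monomer held at its charge. Integrating the fork gives chains begun, C = even level × ln(charged Y / remaining Y), and the impurity consumed plus C must equal the initiator charge, 2.55 mM.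

Trying Y at the even level gives a sum of 2.82 mM, which is too much. Halving the excess gives Y = 0.828 mM and a sum of 2.56 mM, which is close enough. So C is 0.790 mM in both flasks.

Each living end then takes one transfer agent. With T0 the transfer agent charged, free monomer's logarithmic fall through growth, the reach, is R = (k5/k4) ln(T0/(T0 − C)). The length before uncatalysed loss is the monomer taken up divided by C:

- alder: T0 1.50 mM, R 4.89, monomer taken 99.2%, length 62.8
- ash: T0 5.00 mM, R 1.12, monomer taken 67.5%, length 42.7

Reading down the rows, C does not change, but alder's reach is larger than ash's. Alder's length therefore exceeds ash's by more than the margin. Step 6 also takes monomer, though with C of living ends it runs slower than growth, so we expect both lengths somewhat below these rows.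

The forecast says alder, with 57 and 40, both below our rows, and holds that length turns on “how much monomer each run converts before transfer agent kills the living ends”.

The simulation gives alder, with 57.7 in alder and 40.9 in ash. Alder's dead chains and living ends add up to 0.773 mM at 20.0 h, against our 0.790 mM. Alder's length has moved by 10% at 2.29 mM and at 2.93 mM of impurity, and by the same amount at 4.7 mol% and at 5.6 mol% of initiator. The neighbour is ash with 0.0065 M of impurity, of which 65.3% remains at 20.0 h. The even level then gives C = 0.295 mM, against 2.93 × 10⁻⁴ M of dead chain. Its 30.9% of monomer in chains, divided by that C, gives 52.4, and the simulated length is 52.7.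

Its constants come from no measurement; what happens was integrated by code.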